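At early times the two earlier flasks part over the intermediate: at 30.0 s Tuesday's run holds 22% of it with 11% product, and Thursday's holds 7% with 75%.

the same everywhere: catalyst 0.053 mol%; added ligand 5.3 µM

| flask | substrate | partner | remark | time |
|---|---|---|---|---|
| Tuesday's | 6.4 mM | 1.1 equiv | run made earlier |  |
| Thursday's | 26 mM | 1.1 equiv | run made earlier |  |
| south-east | 1.5 mM | 1.10 equiv |  | 2.0 min |
| west | 3.0 mM | 1.10 equiv |  | 2.0 min |
| north-east | 6.0 mM | 1.10 equiv |  | 2.0 min |
| south-west | 12 mM | 1.10 equiv |  | 2.0 min |
| south | 25 mM | 1.10 equiv |  | 2.0 min |

- Tuesday's (time / s: intermediate / %, product / %, substrate / %): 10.0: 15, 2, 83; 20.0: 19, 6, 73; 30.0: 22, 11, 66; 60.0: 19, 27, 54; 120: 18, 44, 41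
- Thursday's (time / s: intermediate / %, product / %, substrate / %): 10.0: 10, 48, 44; 30.0: 7, 75, 18; 60.0: 0, 91, 7; 80.0: 4, 94, 4; 120: 1, 96, 3

(scatter of a reading: 1.5 percentage points)

- "hardly changes" means that all values lie within two and a half points (for a concentration: within two and a half percent of the largest)

- [intermediate] at the end for south-east, west, north-east, south-west, south, in this order
- how the row runs (hardly changes / rises, then falls / rises all the way / falls all the way / falls, then rises)

Two chemists argue over this. The first holds a threshold view: the added ligand titrates the catalyst, and catalyst equals added ligand at a substrate charge of 10.0 mM, so turnover should jump there. I hold a smooth view, with no step anywhere.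

Between 60.0 s and 120 s Tuesday's run gains 17 percentage points of product on about 18.5% of intermediate, so it reads 0.0153 s⁻¹. This product gained per second per intermediate standing is the drain constant, a pseudo-first-order constant for that flask. Partner and catalyst are both charged in proportion to substrate, so if both act in the drain, it goes with the square of the charge. Thursday's run, from 10.0 s to 30.0 s, reads 0.159 s⁻¹. That is a factor 10.4, while the charge ratio is 4.06 and its square 16.5. With a scatter of 1.5 points on so little intermediate, that reading is rough.

Now I solve both ends. Drain constant times 2.0 min gives 0.101 for south-east, so little is drained there and the intermediate grows with the charge: Tuesday's 22% would make 0.330 mM. It gives 28.0 for south, where Thursday's last reading of 1% would make 0.250 mM. The ends join where the product equals one, at 4.72 mM, and I expect the row to turn near there.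

The forecast, from the threshold side, expects “a sharp increase in turnover once catalyst exceeds ligand” and gives 0.36 mM, 0.66 mM, 1.05 mM, 0.7 mM and 0.35 mM: rises, then falls.

The simulation gives 0.401 mM, 0.749 mM, 1.00 mM, 0.794 mM and 0.242 mM: rises, then falls.

    substrate + catalyst ⇌ catalyst + intermediate (K = 0.450, k = 13700 M⁻¹ s⁻¹)
    partner + catalyst + intermediate → catalyst + product (k = 1.63 × 10⁶ M⁻² s⁻¹)
    catalyst + added ligand ⇌ idle complex, settled at all times (K = 1.40 × 10⁵ M⁻¹)

The row turns at 6.6 mM, above the 4.72 mM reckoned. Free catalyst moves gently, from 59.0% of the catalyst charged in south-east to 76.5% in south, with no step, and the idle complex holds 41.0% in south-east against 23.5% in south. In south-east, the drain product of 0.101 on a rough mean of 24.0% intermediate gives 2.42% product, and that flask holds 2.81% after 2.00 min.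

The runs were computed with constants of no real substance.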